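The route rests on cutting the C4–C4a bond that joins the pyranone ring C to ring A. Ring A is a mirror-symmetric phloroglucinol unit, so its two carbons ortho to O1 are identical and each is activated by three oxygens. An acyl cation tethered through O1 and C2 can therefore close ring C at carbon without any regiochemical question. The key step does this in one operation: an (E)-2-allyloxy-3-aryloxy-3-(4-methoxyphenyl)acrylic acid, with the O1–C2 aryl ether, the C3 oxygen and the 4-methoxyphenyl group already in place and the carboxyl cis to the 3,5-bis(benzyloxy)phenoxy group, is cyclised to the fully protected flavonol. Orthogonal allyl and benzyl ethers then let the C3 hydroxyl alone be sulfated.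

Key step: step 6

Assumption: 3,5-bis(benzyloxy)phenol and 4-methoxybenzoyl chloride are purchased; sulfate monoesters 13 and 14 are written as neutral hydrogen sulfates but would be handled as sodium salts (NaHCO3 work-up), the free acid being released only by cold H+ exchange.

Design remark: the aroyl group is delivered as its acid chloride at −78 °C instead of by an equilibrating ester condensation, because an α-allyloxy ester enolate undergoes [2,3]-Wittig rearrangement on warming; every step that carries the allyl enol ether is kept at or below 40 °C to stay clear of its [3,3] shift.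

Step 1
Reactants: 1 methyl glycolate
Product: 2 methyl 2-(allyloxy)acetate
Conditions: allyl bromide, Ag2O, Et2O, rt, dark
Reagents that add atoms: allyl bromide, C=CCBr
Why: Ag2O-promoted Williamson etherification alkylates the hydroxyl without forming a free alkoxide, so the methyl ester should not transesterify or self-condense.

Step 2
Reactants: 2 methyl 2-(allyloxy)acetate; 3 4-methoxybenzoyl chloride
Product: 5 methyl 2-(allyloxy)-3-(4-methoxyphenyl)-3-oxopropanoate (racemic), via lithium ester enolate 4 (not isolated)
Conditions: 2 (2.1 equiv), LiN(SiMe3)2 (2.1 equiv), THF, −78 °C; then 3 (1.0 equiv), −78 °C; AcOH, −78 °C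
Reagents that add atoms: none
Why: Claisen-type C-acylation of a preformed lithium ester enolate by an aroyl chloride (Rathke conditions) is fast at −78 °C, where the [2,3]-Wittig shift of the enolate should not compete, and the second equivalent of enolate takes up the acidic C2 proton of the product so that it is not acylated twice.

Step 3
Reactants: 5 methyl 2-(allyloxy)-3-(4-methoxyphenyl)-3-oxopropanoate
Product: 6 methyl (E)-2-(allyloxy)-3-(4-methoxyphenyl)-3-(tosyloxy)acrylate (tosyloxy cis to the ester)
Conditions: TsCl, TMEDA, LiCl, MeCN, 0 °C to rt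
Reagents that add atoms: p-toluenesulfonyl chloride, Cc1ccc(cc1)S(Cl)(=O)=O
Why: Enol O-sulfonylation of an α-substituted β-keto ester, in which Li+ chelation between the enolate oxygen and the ester carbonyl should fix the geometry with tosyloxy cis to the ester, while the stabilised enolate does not rearrange at this temperature.

Step 4
Reactants: 6 methyl (E)-2-(allyloxy)-3-(4-methoxyphenyl)-3-(tosyloxy)acrylate; 7 3,5-bis(benzyloxy)phenol
Product: 8 methyl (E)-2-(allyloxy)-3-[3,5-bis(benzyloxy)phenoxy]-3-(4-methoxyphenyl)acrylate (aryloxy cis to the ester)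
Conditions: Cs2CO3, DMF, rt to 40 °C
Reagents that add atoms: none
Why: Nucleophilic vinylic substitution by addition–elimination, in which the cesium phenoxide adds at C3 of the β-sulfonyloxy acrylate and the resulting ester enolate expels tosylate before it rotates, which should retain the geometry, although either isomer would serve the ring closure.

Step 5
Reactants: 8 methyl (E)-2-(allyloxy)-3-[3,5-bis(benzyloxy)phenoxy]-3-(4-methoxyphenyl)acrylate
Product: 9 (E)-2-(allyloxy)-3-[3,5-bis(benzyloxy)phenoxy]-3-(4-methoxyphenyl)acrylic acid
Conditions: LiOH·H2O, THF/MeOH/H2O, rt to 40 °C; then 1 M HCl to pH 3, 0 °C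
Reagents that add atoms: lithium hydroxide, [Li+].[OH-]
Why: Saponification by acyl–oxygen cleavage, the usual way to free β-aryloxyacrylic acids before chromone closure; C3 is shielded and donor-substituted so hydroxide should not displace the aryloxide, and cold dilute acid should spare both enol ethers.

Step 6
Reactants: 9 (E)-2-(allyloxy)-3-[3,5-bis(benzyloxy)phenoxy]-3-(4-methoxyphenyl)acrylic acid
Product: 11 3-(allyloxy)-5,7-bis(benzyloxy)-2-(4-methoxyphenyl)-4H-chromen-4-one, via mixed trifluoroacetic anhydride 10 (not isolated)
Conditions: (CF3CO)2O (3 equiv), CH2Cl2, 0 °C to rt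
Reagents that add atoms: none
Why: Trifluoroacetic anhydride turns the acid into its mixed anhydride, which, directly or after loss of trifluoroacetate to a donor-stabilised acylium ion, is attacked by the ring A carbon ortho to the ether oxygen; proton loss from the Wheland intermediate restores ring A and leaves the pyran-4-one. This is the intramolecular Friedel–Crafts acylation by which β-aryloxyacrylic and β-aryloxycinnamic acids are closed to chromones and flavones. Ring C forms as a six-membered ring by exo attack on the acyl carbon (6-exo-trig on the anhydride carbonyl), and because the O1–C2 ether is already present only the C4–C4a bond has to be made. No stereocentre is created. The site selectivity comes from the substrate: the two carbons ortho to O1 are equivalent by symmetry and each is ortho to O1, ortho to one benzyloxy group and para to the other, whereas ring B could be reached only from the other alkene geometry, at a carbon meta to its methoxy group, to give a strained indenone, and the tetrasubstituted alkene offers no site for C-trifluoroacetylation. The (E) geometry places the carboxyl cis to the aryloxy group, a (Z) isomer could equilibrate by reversible protonation at C2 of the push–pull alkene, and the mild acidity at 0 °C to rt is chosen so that the benzyl ethers and the allyl enol ether should stay in place.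

Step 7
Reactants: 11 3-(allyloxy)-5,7-bis(benzyloxy)-2-(4-methoxyphenyl)-4H-chromen-4-one
Product: 12 5,7-bis(benzyloxy)-3-hydroxy-2-(4-methoxyphenyl)-4H-chromen-4-one
Conditions: Pd(PPh3)4 (5 mol%), morpholine, THF, rt
Reagents that add atoms: none
Why: Tsuji–Trost deallylation, in which zerovalent palladium ionises the allyl enol ether because the flavonolate is a good leaving group and morpholine traps the π-allyl fragment, while the benzyl ethers are inert.

Step 8
Reactants: 12 5,7-bis(benzyloxy)-3-hydroxy-2-(4-methoxyphenyl)-4H-chromen-4-one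
Product: 13 5,7-bis(benzyloxy)-2-(4-methoxyphenyl)-4-oxo-4H-chromen-3-yl hydrogen sulfate
Conditions: SO3·pyridine (5 equiv), pyridine, 40 °C
Reagents that add atoms: sulfur trioxide–pyridine complex, [O-]S(=O)(=O)[n+]1ccccc1
Why: O-sulfonation with an SO3–amine complex of the only free hydroxyl, C3–OH, since O5 and O7 are benzylated and the methoxy group is inert, so no regiochemical question arises.

Step 9
Reactants: 13 5,7-bis(benzyloxy)-2-(4-methoxyphenyl)-4-oxo-4H-chromen-3-yl hydrogen sulfate
Product: 14 kaempferide 3-O-sulfate
Conditions: H2 (1 atm), 10% Pd/C, MeOH/THF, rt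
Reagents that add atoms: none
Why: Hydrogenolysis of both aryl benzyl ethers on palladium under neutral conditions, where the sulfate monoester salt and the chromone C2=C3 bond should survive, as is usual for benzyl-protected flavonoid sulfates.

Compound list
1 | methyl glycolate | COC(=O)CO | starting material
2 | methyl 2-(allyloxy)acetate | COC(=O)COCC=C | intermediate
3 | 4-methoxybenzoyl chloride | COc1ccc(cc1)C(Cl)=O | starting material
4 | lithium 2-(allyloxy)-1-methoxyethen-1-olate (O–Li cis to the allyloxy oxygen) | [Li+].[O-]/C(OC)=C\OCC=C | intermediate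
5 | methyl 2-(allyloxy)-3-(4-methoxyphenyl)-3-oxopropanoate (racemic) | COC(=O)C(OCC=C)C(=O)c1ccc(OC)cc1 | intermediate
6 | methyl (E)-2-(allyloxy)-3-(4-methoxyphenyl)-3-(tosyloxy)acrylate | COC(=O)/C(OCC=C)=C(\OS(=O)(=O)c1ccc(C)cc1)c1ccc(OC)cc1 | intermediate
7 | 3,5-bis(benzyloxy)phenol | Oc1cc(OCc2ccccc2)cc(OCc2ccccc2)c1 | starting material
8 | methyl (E)-2-(allyloxy)-3-[3,5-bis(benzyloxy)phenoxy]-3-(4-methoxyphenyl)acrylate | COC(=O)/C(OCC=C)=C(\Oc1cc(OCc2ccccc2)cc(OCc2ccccc2)c1)c1ccc(OC)cc1 | intermediate
9 | (E)-2-(allyloxy)-3-[3,5-bis(benzyloxy)phenoxy]-3-(4-methoxyphenyl)acrylic acid | OC(=O)/C(OCC=C)=C(\Oc1cc(OCc2ccccc2)cc(OCc2ccccc2)c1)c1ccc(OC)cc1 | intermediate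
10 | (E)-2-(allyloxy)-3-[3,5-bis(benzyloxy)phenoxy]-3-(4-methoxyphenyl)acrylic trifluoroacetic anhydride | O=C(OC(=O)C(F)(F)F)/C(OCC=C)=C(\Oc1cc(OCc2ccccc2)cc(OCc2ccccc2)c1)c1ccc(OC)cc1 | intermediate
11 | 3-(allyloxy)-5,7-bis(benzyloxy)-2-(4-methoxyphenyl)-4H-chromen-4-one | C=CCOc1c(-c2ccc(OC)cc2)oc2cc(OCc3ccccc3)cc(OCc3ccccc3)c2c1=O | intermediate
12 | 5,7-bis(benzyloxy)-3-hydroxy-2-(4-methoxyphenyl)-4H-chromen-4-one | COc1ccc(-c2oc3cc(OCc4ccccc4)cc(OCc4ccccc4)c3c(=O)c2O)cc1 | intermediate
13 | 5,7-bis(benzyloxy)-2-(4-methoxyphenyl)-4-oxo-4H-chromen-3-yl hydrogen sulfate | COc1ccc(-c2oc3cc(OCc4ccccc4)cc(OCc4ccccc4)c3c(=O)c2OS(=O)(=O)O)cc1 | intermediate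
14 | kaempferide 3-O-sulfate, 5,7-dihydroxy-2-(4-methoxyphenyl)-4-oxo-4H-chromen-3-yl hydrogen sulfate | COc1ccc(-c2oc3cc(O)cc(O)c3c(=O)c2OS(=O)(=O)O)cc1 | target

Total step count: 9. Longest linear sequence: 9 steps (1 to 14).

Steps most likely to fail

Step 4. Conjugate addition to the tetrasubstituted, donor-substituted enol tosylate may be slow. The phenoxide may then attack sulfur and transfer the sulfonyl group, or the allyl enol ether may undergo its [3,3] shift if heating is needed.

Step 6. Acid-promoted ionisation or [3,3] shift of the allyl group at the enol ether, or loss of the peri benzyl group, may outrun or follow the acylation. The fallback keeps the same C4–C4a Friedel–Crafts closure but runs it on a substrate without an oxygen at C3 and adds that oxygen afterwards. It sets out from 7.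
- Base-mediated conjugate addition of 7 to purchased methyl 3-(4-methoxyphenyl)propiolate (K2CO3, DMF, 60 °C; anti addition) would give methyl (Z)-3-[3,5-bis(benzyloxy)phenoxy]-3-(4-methoxyphenyl)acrylate F1.
- Saponification would give (Z)-3-[3,5-bis(benzyloxy)phenoxy]-3-(4-methoxyphenyl)acrylic acid F2.
- Ring closure with (CF3CO)2O in CH2Cl2 would give 5,7-bis(benzyloxy)-2-(4-methoxyphenyl)-4H-chromen-4-one F3.
- C3 lithiation with LiN(iPr)2 at −78 °C, borylation with B(OMe)3 and oxidation with H2O2/AcOH would come back to the route at 12.

Step 8. Sulfation of the hydrogen-bonded, weakly nucleophilic C3 hydroxyl may stay incomplete, and the sulfate may hydrolyse during work-up or chromatography. The fallback carries the sulfate as a neutral, chromatographable diester. It sets out from 12.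
- Treating 12 with 2,2,2-trichloroethyl chlorosulfate, Et3N and DMAP in THF would give 5,7-bis(benzyloxy)-2-(4-methoxyphenyl)-4-oxo-4H-chromen-3-yl 2,2,2-trichloroethyl sulfate F4.
- Transfer hydrogenolysis (10% Pd/C, HCO2NH4, MeOH, rt) would remove the trichloroethyl group and both benzyl ethers in one operation and come back to the route at 14.

Further compounds
F1 | step 6 | methyl (Z)-3-[3,5-bis(benzyloxy)phenoxy]-3-(4-methoxyphenyl)acrylate | COC(=O)/C=C(\Oc1cc(OCc2ccccc2)cc(OCc2ccccc2)c1)c1ccc(OC)cc1
F2 | step 6 | (Z)-3-[3,5-bis(benzyloxy)phenoxy]-3-(4-methoxyphenyl)acrylic acid | OC(=O)/C=C(\Oc1cc(OCc2ccccc2)cc(OCc2ccccc2)c1)c1ccc(OC)cc1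
F3 | step 6 | 5,7-bis(benzyloxy)-2-(4-methoxyphenyl)-4H-chromen-4-one | COc1ccc(-c2cc(=O)c3c(OCc4ccccc4)cc(OCc4ccccc4)cc3o2)cc1
F4 | step 8 | 5,7-bis(benzyloxy)-2-(4-methoxyphenyl)-4-oxo-4H-chromen-3-yl 2,2,2-trichloroethyl sulfate | COc1ccc(-c2oc3cc(OCc4ccccc4)cc(OCc4ccccc4)c3c(=O)c2OS(=O)(=O)OCC(Cl)(Cl)Cl)cc1
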